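## The problem

The target is a (3S)-isoflavan. Ring A is fused to the oxygen ring (O1, C2, C3, C4) of a chroman, and a pentasubstituted benzene, ring B, is attached to C3 through the single bond C3–C1'. C3 is the only stereocentre, so nothing in the molecule can relay configuration to it. It has to be set by a catalyst and then kept from enolising whenever a carbonyl group sits next to it, all the more because O1 is β to such a carbonyl and could leave by retro-oxa-Michael opening. Ring B carries four contiguous oxygens on C2'–C5'; only the one on C3', wedged between two methoxy groups, is a free hydroxyl, and ring A carries a free 7-hydroxyl beside an 8-methoxy group. No reagent will pick one methyl ether out of such a set at the end, so the oxygens must be told apart when the rings are assembled. Both arenes are electron-rich and the free phenols oxidise readily, which argues against strong oxidants late in the route and for releasing the two hydroxyls last. A direct C3–C1' coupling would need a fully substituted aryl partner and a configurationally defined secondary carbon, a poor combination. The feature that opens another way is that C2', C3', C4' and C5' of ring B, each bearing oxygen, correspond one for one to the four carbons of squaric acid, while C6' (bearing H) and C1' (bearing the chroman) correspond to a vinyl group on C3. Ring B can therefore be grown onto a finished, enantiopure chroman.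

## Retrosynthesis

**Unmasking (20 from 19 from 18).** The two free hydroxyls of 20 are traced back to an isopropyl ether on O3' and a benzyl ether on O7 in 19. Both can be cleaved by BCl3 while the four methyl ethers stay. Compound 19 comes from phenol 18 by methylation of its single free hydroxyl at C2'. This order lets the ring-forming step deliver exactly one free OH, so no selective demethylation is ever needed. The forward reaction must cleave a secondary alkyl ether and a benzyl ether without touching the flanking methoxy groups.

**Ring B (18 from 15).** The bond C1'–C2' is cut. Phenol 18 is read as the enol of cyclohexadienone 17, formed by 6π closure of dienylketene 16, which comes from 4π opening of cyclobutenone 15. The neighbouring cut, C3–C1', would require the pentasubstituted arene as a separate fragment and a stereodefined coupling at a secondary carbon. Cutting inside ring B removes that arene from the list of things to be made. Precursor 15 is simpler by a whole aromatic ring and its substitution pattern. The forward step needs the 4-methoxy group to rotate outward so that the alkenyl group turns inward.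

**Cyclobutenone (15 from 14 from 10 and 11).** The bond between the vinyl carbon (future C6') and the ring carbon (future C5') is cut. Alkenyllithium 12, made from iodide 10, adds to one carbonyl of diisopropyl squarate 11, and alkoxide 13 is methylated to 14. Because 11 is symmetrical, the C–C bond formation poses no regiochemical question. In 14 the three alkoxy groups differ in kind: only the one on C3 is a vinylogous ester. Exchanging it for methoxy gives 15 and leaves isopropoxy on the carbon that becomes C3'. A mixed isopropyl methyl squarate would reach 15 one step sooner, but with no control over which carbonyl is attacked.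

**Vinyl iodide (10 from 9 from 8 from 7).** The C1'=C6' double bond is cut by a Takai iodo-olefination of aldehyde 9, which comes from acid 7 through alcohol 8. Two redox steps are the price for setting the stereocentre at the acid stage, where the carboxyl group can direct a catalyst. The forward sequence must not epimerise 9.

**Stereocentre (7 from 6).** The two hydrogens on C3 and C4 are removed. Acid 7 comes from 2H-chromene-3-carboxylic acid 6 by BINAP–ruthenium asymmetric hydrogenation. An auxiliary-based alkylation would take more steps and a stoichiometric controller. Here the stereocentre is set catalytically on a flat, easily made substrate.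

**Chromene (6 from 5 from 3 and 4).** O1–C2 and C3–C4 are cut together. Ester 5 is the annulation product of salicylaldehyde 3 with tert-butyl acrylate 4, and acid 6 follows by acidolysis. One step brings in C2, C3 and the carboxyl carbon that later becomes C1'.

**Ring A (3 from 2 from 1).** Aldehyde 3 comes from 2-methoxyresorcinol 1 by formylation to 2 and benzylation of the hydroxyl para to the formyl group. The symmetry of 1 makes the formylation unambiguous.

## Roads not taken

Alternative 1: Here C3–C4 is cut on an open-chain ether in which ring B (carrying a diazoacetate on C1') and ring A are linked through a benzylic ether oxygen on C2' (diazo ester A1). A chiral divalent rhodium carboxylate dimer such as Rh2(R-PTTL)4 would turn A1 into a carbene that inserts into the ether-activated benzylic C–H bond and closes the cis-dihydrobenzofuran A2, whose carbon 3 is C3 of the target. Hydrogenolysis of the benzylic C–O bond, ester reduction, release of the ring A phenol and closure of the pyran would follow.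
- Merits: the two arenes are joined by a simple etherification, C3 is set catalytically in the bond-forming step, and this insertion is a well-established route to 2-aryl-2,3-dihydrobenzofuran-3-carboxylates.
- Weak points: ring B must be supplied as a pentasubstituted benzene with its oxygens already differentiated, so the hardest part of the problem moves into a starting material. In A2 the stereocentre that matters is benzylic and α to an ester, the most acidic position in the molecule, and it must survive several further operations. The second stereocentre made in the key step is discarded, and four or five steps remain after the key step.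
- Comparison: this road is more convergent, and its key step has closer precedent on its own substrate class than the alkoxy exchange of the chosen plan. The chosen plan sets against it that the oxygen pattern is created from a symmetrical commodity squarate, and that C3 is never acidic after step 8.

Alternative 2: Here C2–C3 and C3–C1' are both made on boron. Dichloromethyllithium with ZnCl2 would insert a chloromethine carbon into the C–B bond of the alkoxymethyl boronic ester A3, and the ring B Grignard reagent A4 would displace chloride in a second 1,2-shift to give A5. A further one-carbon homologation, coupling to a ring A aryl halide, deprotection and ring closure would follow.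
- Merits: the stereocontrol comes from the C2-symmetric diol and is among the most reliable known, independent of the substrate; the route is modular and every step is of a known type.
- Weak points: it too needs the fully differentiated ring B as an aryl metal. It uses a stoichiometric chiral director and cryogenic carbenoid chemistry. The boron of A5 must still be turned into the C3–C4 bond by an sp3–sp2 coupling next to a β-alkoxy group, which invites elimination when ate complexes form. About as many steps follow the key step as precede it.
- Comparison: in stereochemical certainty this road is better than a catalytic hydrogenation whose sense has to be confirmed. The chosen plan sets against it catalytic asymmetric induction, a single linear assembly from three cheap materials, and a ring B built with its oxygens in place.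

Alternative 3: Here C2–C3 and C3–C4 are cut at once. The chlorocarbene released from chlorodiazirine A6 would cyclopropanate the C2=C3 bond of benzofuran A7; opening of the adduct with loss of chloride would expand the furan to the 3-arylbenzopyrylium salt A8. Reduction to the chroman level would follow, and C3 would have to be set in that reduction.
- Merits: it is the shortest assembly of the skeleton, and the ring A partner is trivial.
- Weak points: carbon-atom insertion of this kind is established for electron-rich nitrogen heteroarenes. A benzofuran is a weaker nucleophile, and the carbene from A6, carrying three donor oxygens with one ortho, is a weaker electrophile, so the pair is doubly mismatched. A6 must be made by hypochlorite oxidation of an amidine on a very electron-rich ring. A8 is achiral, so the stereocentre depends on a later asymmetric reduction of a hindered, ortho-substituted 3-aryl heterocycle. Ring B is again a pre-made pentasubstituted arene.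
- Comparison: on step count this road would clearly win if both uncertain steps worked. The chosen plan sets against it that only one of its steps lacks direct precedent, and that its stereocentre is set on a simple acid by a well-tried reaction.

Key step: step 11

**Remarks on the chemistry (assumptions).**
- The facial sense of Ru(OAc)2(BINAP) on acid 6 is taken to follow that of (E)-2-methylbut-2-enoic acid, which has the same arrangement of carboxyl group and β-substituent. On this basis the (S)-ligand is assigned to give (R)-7. The sense has to be confirmed at this stage, and the (R)-ligand is used instead if the assignment is reversed.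
- C4 of cyclobutenones 13–15 is formed without control and is left unspecified in the structures; it is lost in step 11.

## Route

Step 1
Reactants: 1 2-methoxyresorcinol (2-methoxybenzene-1,3-diol)
Product: 2 2,4-dihydroxy-3-methoxybenzaldehyde
Conditions: POCl3, DMF, MeCN, 0 → 25 °C; then H2O, 50 °C
Reagents that add atoms: N,N-dimethylformamide, CN(C)C=O; water, O
Why: Vilsmeier–Haack formylation of a resorcinol; the two open positions ortho to one hydroxyl and para to the other are equivalent and the position meta to both is not attacked, so a single aldehyde should result after hydrolysis of the iminium salt.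

Step 2
Reactants: 2 2,4-dihydroxy-3-methoxybenzaldehyde
Product: 3 4-(benzyloxy)-2-hydroxy-3-methoxybenzaldehyde
Conditions: BnBr (1.05 equiv), NaHCO3, MeCN, 80 °C
Reagents that add atoms: benzyl bromide, BrCc1ccccc1
Why: Williamson etherification under weak base; the 4-hydroxyl, para to the formyl group, is the more acidic and is free, whereas the 2-hydroxyl is held in a hydrogen bond to the aldehyde, so mono-benzylation at O4 is expected as for 2,4-dihydroxybenzaldehyde itself.

Step 3
Reactants: 3 4-(benzyloxy)-2-hydroxy-3-methoxybenzaldehyde; 4 tert-butyl acrylate
Product: 5 tert-butyl 7-(benzyloxy)-8-methoxy-2H-chromene-3-carboxylate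
Conditions: DABCO (1 equiv), CHCl3/H2O, 25 °C
Reagents that add atoms: none
Why: DABCO-mediated Baylis–Hillman reaction of the salicylaldehyde followed by intramolecular oxa-Michael addition of the phenol and loss of water; the tert-butyl ester suppresses the competing lactonisation to a coumarin.

Step 4
Reactants: 5 tert-butyl 7-(benzyloxy)-8-methoxy-2H-chromene-3-carboxylate
Product: 6 7-(benzyloxy)-8-methoxy-2H-chromene-3-carboxylic acid
Conditions: CF3CO2H/CH2Cl2 (1:4), 0 → 25 °C
Reagents that add atoms: none
Why: Acidolysis of a tert-butyl ester with loss of isobutylene; the aryl benzyl ether and the electron-poor conjugated alkene should tolerate dilute trifluoroacetic acid at room temperature for the short time needed.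

Step 5
Reactants: 6 7-(benzyloxy)-8-methoxy-2H-chromene-3-carboxylic acid
Product: 7 (R)-7-(benzyloxy)-8-methoxychromane-3-carboxylic acid
Conditions: Ru(OAc)2[(S)-BINAP] (1 mol %), H2 (5 atm), MeOH, 25 °C
Reagents that add atoms: none
Why: BINAP–ruthenium asymmetric hydrogenation of an α-substituted β-aryl acrylic acid, in which the carboxylate binds the metal and hydrogen is delivered to one face of the C3=C4 bond; this sets C3, the only stereocentre, with the ligand enantiomer chosen as stated in the assumption, and the homogeneous catalyst does not cleave the benzyl ether.

Step 6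
Reactants: 7 (R)-7-(benzyloxy)-8-methoxychromane-3-carboxylic acid
Product: 8 (S)-[7-(benzyloxy)-8-methoxychroman-3-yl]methanol
Conditions: LiAlH4, THF, 0 → 25 °C
Reagents that add atoms: none
Why: Hydride reduction of a carboxylic acid to the primary alcohol; C3 is not touched, and its descriptor changes from R to S only because the substituent priorities change.

Step 7
Reactants: 8 (S)-[7-(benzyloxy)-8-methoxychroman-3-yl]methanol
Product: 9 (R)-7-(benzyloxy)-8-methoxychromane-3-carbaldehyde
Conditions: Dess–Martin periodinane, NaHCO3, CH2Cl2, 0 °C
Reagents that add atoms: none
Why: Dess–Martin oxidation under buffered, non-basic conditions, chosen because 9 is enolisable at C3 and could lose its configuration by enolisation or retro-oxa-Michael opening; the aldehyde is used at once without chromatography.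

Step 8
Reactants: 9 (R)-7-(benzyloxy)-8-methoxychromane-3-carbaldehyde
Product: 10 (S)-7-(benzyloxy)-3-[(E)-2-iodovinyl]-8-methoxychromane
Conditions: CrCl2 (6 equiv), CHI3 (2 equiv), THF, 0 → 25 °C, dark
Reagents that add atoms: iodoform, IC(I)I
Why: Takai iodo-olefination; the geminal dichromium reagent is only weakly basic and is routinely applied to α-branched aldehydes without epimerisation, giving mainly the (E)-iodoalkene. A minor (Z)-isomer is harmless because both geometries lead to the same arene in step 11.

Step 9
Reactants: 10 (S)-7-(benzyloxy)-3-[(E)-2-iodovinyl]-8-methoxychromane; 11 diisopropyl squarate (3,4-diisopropoxycyclobut-3-ene-1,2-dione)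
Product: 14 4-[(E)-2-((S)-7-benzyloxy-8-methoxychroman-3-yl)vinyl]-2,3-diisopropoxy-4-methoxycyclobut-2-en-1-one (both C4 epimers), via alkenyllithium 12 (not isolated), via lithium alkoxide 13 (not isolated)
Conditions: t-BuLi (2.0 equiv), Et2O, −78 °C; cannulated into 11, THF, −78 °C; then MeOTf (3 equiv), −78 → 0 °C
Reagents that add atoms: methyl trifluoromethanesulfonate, COS(=O)(=O)C(F)(F)F
Why: Iodine–lithium exchange proceeds with retention of the alkene geometry, and the alkenyllithium adds 1,2 to one carbonyl of the symmetrical squarate, so no regiochemical question arises. Trapping the tertiary lithium alkoxide with methyl triflate in the same flask installs the methyl ether that becomes the 5'-methoxy group. The new quaternary carbon forms as both epimers, which converge in step 11.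

Step 10
Reactants: 14 4-[(E)-2-((S)-7-benzyloxy-8-methoxychroman-3-yl)vinyl]-2,3-diisopropoxy-4-methoxycyclobut-2-en-1-one
Product: 15 4-[(E)-2-((S)-7-benzyloxy-8-methoxychroman-3-yl)vinyl]-2-isopropoxy-3,4-dimethoxycyclobut-2-en-1-one (both C4 epimers)
Conditions: NaOMe (0.3 equiv), MeOH/THF (4:1), 0 → 25 °C
Reagents that add atoms: methanol, CO
Why: Proposed new method: methoxide should add to C3, the only β-carbon of the vinylogous ester, and the tetrahedral intermediate should expel isopropoxide, with methanol as solvent driving the exchange; the C2 isopropoxy group sits on the α-carbon of the enone and the C4 methoxy group on a saturated carbon, so neither can undergo addition–elimination, and the closest known reaction types are the alkoxide transesterification of dialkyl squarates and the displacement of the 3-alkoxy group of 3-alkoxycyclobut-2-enones by amines.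

Step 11
Reactants: 15 4-[(E)-2-((S)-7-benzyloxy-8-methoxychroman-3-yl)vinyl]-2-isopropoxy-3,4-dimethoxycyclobut-2-en-1-one
Product: 18 6-[(S)-7-benzyloxy-8-methoxychroman-3-yl]-2-isopropoxy-3,4-dimethoxyphenol, via dienylketene 16 (not isolated), via cyclohexa-2,4-dienone 17 (not isolated)
Conditions: PhMe (0.02 M, degassed), 110 °C
Reagents that add atoms: none
Why: On heating, the cyclobutenone should undergo thermal conrotatory 4π opening of its C1–C4 bond to the (Z)-dienylketene 16; the ketene carbon (C2') then bonds to the alkene terminus (C1') in a thermal disrotatory 6π electrocyclisation that closes ring B as the six-membered carbocycle 17, and enolisation of 17 gives phenol 18. The closest known reaction type is the thermal ring expansion of squarate-derived 4-alkenyl-4-alkoxy- and 4-alkenyl-4-hydroxycyclobutenones to polyoxygenated phenols and hydroquinones (Moore rearrangement). The selectivity the step needs is torquoselectivity: the 4-methoxy group, a lone-pair donor, rotates outward and thereby forces the alkenyl group inward, into the only geometry from which the ketene can cyclise, whereas outward rotation of the alkenyl group would be unproductive and reversible. No stereocentre is created: the sp3 carbon of 17 is lost on aromatisation, the mixed configuration at C4 of 15 disappears on ring opening, and C3 of the chroman is a spectator that is neither acidic nor involved. The placing of the four oxygens is not a matter of selectivity in this step but of connectivity: the ketene oxygen becomes the only free hydroxyl (C2'), the α-isopropoxy group lands on C3', and the two methoxy groups on C4' and C5'. Either alkene isomer of 15 gives the same product, the (E)-isomer more readily because its chroman substituent points away from the forming bond. High dilution and exclusion of oxygen are meant to keep the ketene from being captured by the product phenol and to protect the electron-rich phenol.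

Step 12
Reactants: 18 6-[(S)-7-benzyloxy-8-methoxychroman-3-yl]-2-isopropoxy-3,4-dimethoxyphenol
Product: 19 (S)-7-(benzyloxy)-3-(3-isopropoxy-2,4,5-trimethoxyphenyl)-8-methoxychromane
Conditions: MeI, K2CO3, DMF, 25 °C
Reagents that add atoms: iodomethane, CI
Why: Williamson methylation of the only free hydroxyl in the molecule; the phenol is hindered but there is no competing site.

Step 13
Reactants: 19 (S)-7-(benzyloxy)-3-(3-isopropoxy-2,4,5-trimethoxyphenyl)-8-methoxychromane
Product: 20 (S)-3-(3-hydroxy-2,4,5-trimethoxyphenyl)-8-methoxychroman-7-ol (CNP0201239.1)
Conditions: BCl3 (5 equiv), C6HMe5 (3 equiv), CH2Cl2, −78 → 0 °C; then H2O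
Reagents that add atoms: none
Why: Lewis-acid dealkylation; BCl3 cleaves aryl isopropyl and aryl benzyl ethers through their stabilised carbocation-like departure well below the temperature at which aryl methyl ethers react, and pentamethylbenzene captures the benzyl cation before it can alkylate the electron-rich rings. C3 is not affected.

## Compound list

1 | 2-methoxyresorcinol (2-methoxybenzene-1,3-diol) | COc1c(O)cccc1O | starting material
2 | 2,4-dihydroxy-3-methoxybenzaldehyde | O=Cc1ccc(O)c(OC)c1O | intermediate
3 | 4-(benzyloxy)-2-hydroxy-3-methoxybenzaldehyde | O=Cc1ccc(OCc2ccccc2)c(OC)c1O | intermediate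
4 | tert-butyl acrylate | C=CC(=O)OC(C)(C)C | starting material
5 | tert-butyl 7-(benzyloxy)-8-methoxy-2H-chromene-3-carboxylate | CC(C)(C)OC(=O)C1=Cc2ccc(OCc3ccccc3)c(OC)c2OC1 | intermediate
6 | 7-(benzyloxy)-8-methoxy-2H-chromene-3-carboxylic acid | OC(=O)C1=Cc2ccc(OCc3ccccc3)c(OC)c2OC1 | intermediate
7 | (R)-7-(benzyloxy)-8-methoxychromane-3-carboxylic acid | OC(=O)[C@H]1COc2c(ccc(OCc3ccccc3)c2OC)C1 | intermediate
8 | (S)-[7-(benzyloxy)-8-methoxychroman-3-yl]methanol | OC[C@H]1COc2c(ccc(OCc3ccccc3)c2OC)C1 | intermediate
9 | (R)-7-(benzyloxy)-8-methoxychromane-3-carbaldehyde | O=C[C@H]1COc2c(ccc(OCc3ccccc3)c2OC)C1 | intermediate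
10 | (S)-7-(benzyloxy)-3-[(E)-2-iodovinyl]-8-methoxychromane | I/C=C/[C@H]1COc2c(ccc(OCc3ccccc3)c2OC)C1 | intermediate
11 | diisopropyl squarate (3,4-diisopropoxycyclobut-3-ene-1,2-dione) | CC(C)OC1=C(OC(C)C)C(=O)C1=O | starting material
12 | (E)-2-[(S)-7-(benzyloxy)-8-methoxychroman-3-yl]vinyllithium | [Li]/C=C/[C@H]1COc2c(ccc(OCc3ccccc3)c2OC)C1 | intermediate
13 | lithium 1-[(E)-2-((S)-7-benzyloxy-8-methoxychroman-3-yl)vinyl]-2,3-diisopropoxy-4-oxocyclobut-2-en-1-olate (both epimers at the ring carbon) | O=C1C(OC(C)C)=C(OC(C)C)C1(O[Li])/C=C/[C@H]1COc2c(ccc(OCc3ccccc3)c2OC)C1 | intermediate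
14 | 4-[(E)-2-((S)-7-benzyloxy-8-methoxychroman-3-yl)vinyl]-2,3-diisopropoxy-4-methoxycyclobut-2-en-1-one (both C4 epimers) | O=C1C(OC(C)C)=C(OC(C)C)C1(OC)/C=C/[C@H]1COc2c(ccc(OCc3ccccc3)c2OC)C1 | intermediate
15 | 4-[(E)-2-((S)-7-benzyloxy-8-methoxychroman-3-yl)vinyl]-2-isopropoxy-3,4-dimethoxycyclobut-2-en-1-one (both C4 epimers) | O=C1C(OC(C)C)=C(OC)C1(OC)/C=C/[C@H]1COc2c(ccc(OCc3ccccc3)c2OC)C1 | intermediate
16 | (3Z,5E)-6-[(S)-7-benzyloxy-8-methoxychroman-3-yl]-2-isopropoxy-3,4-dimethoxyhexa-1,3,5-trien-1-one (dienylketene) | O=C=C(OC(C)C)/C(OC)=C(OC)\C=C\[C@H]1COc2c(ccc(OCc3ccccc3)c2OC)C1 | intermediate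
17 | 6-[(S)-7-benzyloxy-8-methoxychroman-3-yl]-2-isopropoxy-3,4-dimethoxycyclohexa-2,4-dien-1-one (C6 unspecified) | O=C1C(OC(C)C)=C(OC)C(OC)=CC1[C@H]1COc2c(ccc(OCc3ccccc3)c2OC)C1 | intermediate
18 | 6-[(S)-7-benzyloxy-8-methoxychroman-3-yl]-2-isopropoxy-3,4-dimethoxyphenol | Oc1c(OC(C)C)c(OC)c(OC)cc1[C@H]1COc2c(ccc(OCc3ccccc3)c2OC)C1 | intermediate
19 | (S)-7-(benzyloxy)-3-(3-isopropoxy-2,4,5-trimethoxyphenyl)-8-methoxychromane | COc1c(OC(C)C)c(OC)c(OC)cc1[C@H]1COc2c(ccc(OCc3ccccc3)c2OC)C1 | intermediate
20 | (S)-3-(3-hydroxy-2,4,5-trimethoxyphenyl)-8-methoxychroman-7-ol (CNP0201239.1) | COc1cc([C@H]2COc3c(ccc(O)c3OC)C2)c(OC)c(O)c1OC | target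

## Step count and least certain steps

Total steps: 13. Longest linear sequence: 13 steps (1 to 20; 4 and 11 are bought and enter in steps 3 and 9).

**Step 10 (alkoxy exchange, proposed new method).**
- What may go wrong: methoxide may add 1,2 to the ring carbonyl instead of to C3, and the strained C1–C4 bond may then cleave, because the departing carbanion is allylic and conjugated. The exchange may also stall, because C3 is flanked by a quaternary carbon.
- Fallback (known chemistry throughout): the oxygen pattern is taken from the established preference of organolithium reagents for the ketone-like carbonyl of a semisquarate.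
  - Setting out from 10, lithiation as in step 9 and addition to 3-methoxycyclobut-3-ene-1,2-dione F2, with MeOTf trapping, would give 4-[(E)-2-((S)-7-benzyloxy-8-methoxychroman-3-yl)vinyl]-3,4-dimethoxycyclobut-2-en-1-one F3. F2 is made from dimethyl squarate F1 by LiAlH(OtBu)3 reduction and HCl-induced loss of methanol.
  - The same thermal ring expansion would give 2-[(S)-7-benzyloxy-8-methoxychroman-3-yl]-4,5-dimethoxyphenol F4, in which C3' bears hydrogen.
  - Magnesium-mediated ortho-formylation (MgCl2, Et3N, paraformaldehyde) can only occur at C3' and would give 3-[(S)-7-benzyloxy-8-methoxychroman-3-yl]-2-hydroxy-5,6-dimethoxybenzaldehyde F5.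
  - Methylation (MeI, K2CO3) would give 3-[(S)-7-benzyloxy-8-methoxychroman-3-yl]-2,5,6-trimethoxybenzaldehyde F6.
  - Dakin-type Baeyer–Villiger oxidation (mCPBA; then K2CO3, MeOH) would convert the formyl group into the 3'-hydroxyl of 3-[(S)-7-benzyloxy-8-methoxychroman-3-yl]-2,5,6-trimethoxyphenol F7.
  - Hydrogenolysis (H2, Pd/C) would bring the route back at 20.
  - This costs two more steps in the longest line, plus the preparation of F2, but needs no alkoxy exchange and no BCl3.

**Step 11 (key step).**
- What may go wrong: the ring expansion itself is well supported. The likeliest loss is air oxidation of the very electron-rich para-methoxyphenol at 110 °C and during isolation, together with addition of the phenol to ketene that has not yet cyclised if the solution is too concentrated.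
- Fallback: the material is taken through the stable quinone instead of the phenol. Setting out from 15, the crude thermolysate would be oxidised with PhI(OAc)2 in aqueous MeCN to 2-[(S)-7-benzyloxy-8-methoxychroman-3-yl]-6-isopropoxy-5-methoxy-1,4-benzoquinone F8. Reduction with Na2S2O4 would give 2-[(S)-7-benzyloxy-8-methoxychroman-3-yl]-6-isopropoxy-5-methoxybenzene-1,4-diol F9, and double methylation (Me2SO4, K2CO3, acetone) would return to the route at 19, bypassing 18.

**Step 5 (asymmetric hydrogenation).**
- What may go wrong: insufficient or reversed facial selectivity, because the ring oxygen and the electron-rich arene may change the binding mode on which the analogy to the simple acid rests; the aryl-conjugated trisubstituted alkene may also be reduced slowly.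
- Fallback: the substrate class and catalyst type are changed. Setting out from 5, DIBAL-H reduction would give [7-(benzyloxy)-8-methoxy-2H-chromen-3-yl]methanol F10, a cyclic 2-substituted cinnamyl alcohol. Asymmetric hydrogenation with a cationic iridium phosphine–oxazoline catalyst, [Ir(cod)(tBu-PHOX)]BArF, a standard reaction for this alkene class, would lead directly to 8 and shorten the route by one step.

**Step 13 (double dealkylation).**
- What may go wrong: cleavage may not stop at the two intended ethers. Once O3' and O7 are bound to boron, chelation can activate the flanking methyl ethers, and benzyl transfer to the electron-rich rings competes if the scavenger is outrun.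
- Fallback: the two protecting groups are removed by different reaction types. Setting out from 19, hydrogenolysis (H2, Pd/C, EtOAc) would give (S)-3-(3-isopropoxy-2,4,5-trimethoxyphenyl)-8-methoxychroman-7-ol F11. The single isopropyl ether would then be cleaved with a near-stoichiometric amount of BCl3 at −78 °C, returning to the route at 20.

**Step 3 (chromene annulation).**
- What may go wrong: slow or incomplete Baylis–Hillman addition, because the aldehyde carries three donor oxygens.
- Fallback: setting out from 3, oxa-Michael addition to acrolein and aldol condensation (K2CO3, 1,4-dioxane, reflux) would give 7-(benzyloxy)-8-methoxy-2H-chromene-3-carbaldehyde F12. Pinnick oxidation (NaClO2, NaH2PO4, 2-methylbut-2-ene) would return to the route at 6.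

## Further compounds

F1 | step 10 | dimethyl squarate (3,4-dimethoxycyclobut-3-ene-1,2-dione) | COC1=C(OC)C(=O)C1=O
F2 | step 10 | 3-methoxycyclobut-3-ene-1,2-dione | COC1=CC(=O)C1=O
F3 | step 10 | 4-[(E)-2-((S)-7-benzyloxy-8-methoxychroman-3-yl)vinyl]-3,4-dimethoxycyclobut-2-en-1-one (both C4 epimers) | O=C1C=C(OC)C1(OC)/C=C/[C@H]1COc2c(ccc(OCc3ccccc3)c2OC)C1
F4 | step 10 | 2-[(S)-7-benzyloxy-8-methoxychroman-3-yl]-4,5-dimethoxyphenol | Oc1cc(OC)c(OC)cc1[C@H]1COc2c(ccc(OCc3ccccc3)c2OC)C1
F5 | step 10 | 3-[(S)-7-benzyloxy-8-methoxychroman-3-yl]-2-hydroxy-5,6-dimethoxybenzaldehyde | O=Cc1c(OC)c(OC)cc(c1O)[C@H]1COc2c(ccc(OCc3ccccc3)c2OC)C1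
F6 | step 10 | 3-[(S)-7-benzyloxy-8-methoxychroman-3-yl]-2,5,6-trimethoxybenzaldehyde | O=Cc1c(OC)c(OC)cc(c1OC)[C@H]1COc2c(ccc(OCc3ccccc3)c2OC)C1
F7 | step 10 | 3-[(S)-7-benzyloxy-8-methoxychroman-3-yl]-2,5,6-trimethoxyphenol | Oc1c(OC)c(OC)cc(c1OC)[C@H]1COc2c(ccc(OCc3ccccc3)c2OC)C1
F8 | step 11 | 2-[(S)-7-benzyloxy-8-methoxychroman-3-yl]-6-isopropoxy-5-methoxy-1,4-benzoquinone | O=C1C(OC(C)C)=C(OC)C(=O)C=C1[C@H]1COc2c(ccc(OCc3ccccc3)c2OC)C1
F9 | step 11 | 2-[(S)-7-benzyloxy-8-methoxychroman-3-yl]-6-isopropoxy-5-methoxybenzene-1,4-diol | Oc1c(OC(C)C)c(OC)c(O)cc1[C@H]1COc2c(ccc(OCc3ccccc3)c2OC)C1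
F10 | step 5 | [7-(benzyloxy)-8-methoxy-2H-chromen-3-yl]methanol | OCC1=Cc2ccc(OCc3ccccc3)c(OC)c2OC1
F11 | step 13 | (S)-3-(3-isopropoxy-2,4,5-trimethoxyphenyl)-8-methoxychroman-7-ol | COc1c(OC(C)C)c(OC)c(OC)cc1[C@H]1COc2c(ccc(O)c2OC)C1
F12 | step 3 | 7-(benzyloxy)-8-methoxy-2H-chromene-3-carbaldehyde | O=CC1=Cc2ccc(OCc3ccccc3)c(OC)c2OC1
A1 | alternative 1 | methyl 2-diazo-2-{4,5-dimethoxy-2-[(3-methoxy-2-pivaloyloxy-4-triisopropylsilyloxyphenyl)methoxy]-3-(triisopropylsilyloxy)phenyl}acetate | COC(=O)C(=[N+]=[N-])c1cc(OC)c(OC)c(O[Si](C(C)C)(C(C)C)C(C)C)c1OCc1ccc(O[Si](C(C)C)(C(C)C)C(C)C)c(OC)c1OC(=O)C(C)(C)C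
A2 | alternative 1 | methyl cis-5,6-dimethoxy-2-(3-methoxy-2-pivaloyloxy-4-triisopropylsilyloxyphenyl)-7-(triisopropylsilyloxy)-2,3-dihydrobenzofuran-3-carboxylate | COC(=O)[C@H]1[C@@H](c3ccc(O[Si](C(C)C)(C(C)C)C(C)C)c(OC)c3OC(=O)C(C)(C)C)Oc2c(O[Si](C(C)C)(C(C)C)C(C)C)c(OC)c(OC)cc12
A3 | alternative 2 | [(4-methoxybenzyl)oxy]methylboronic acid (R,R)-1,2-dicyclohexylethane-1,2-diol ester | COc1ccc(COCB2O[C@H](C3CCCCC3)[C@@H](C3CCCCC3)O2)cc1
A4 | alternative 2 | (3-benzyloxy-2,4,5-trimethoxyphenyl)magnesium bromide | COc1cc([Mg]Br)c(OC)c(OCc2ccccc2)c1OC
A5 | alternative 2 | (S)-1-(3-benzyloxy-2,4,5-trimethoxyphenyl)-2-(4-methoxybenzyloxy)ethylboronic acid (R,R)-1,2-dicyclohexylethane-1,2-diol ester | COc1ccc(COC[C@H](c2cc(OC)c(OC)c(OCc3ccccc3)c2OC)B2O[C@H](C3CCCCC3)[C@@H](C3CCCCC3)O2)cc1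
A6 | alternative 3 | 3-(3-benzyloxy-2,4,5-trimethoxyphenyl)-3-chloro-3H-diazirine | COc1cc(C2(Cl)N=N2)c(OC)c(OCc2ccccc2)c1OC
A7 | alternative 3 | 6-benzyloxy-7-methoxybenzofuran | COc1c(OCc2ccccc2)ccc2ccoc12
A8 | alternative 3 | 7-benzyloxy-3-(3-benzyloxy-2,4,5-trimethoxyphenyl)-8-methoxy-1-benzopyrylium chloride | COc1c(OCc2ccccc2)ccc2cc(-c3cc(OC)c(OC)c(OCc4ccccc4)c3OC)c[o+]c12.[Cl-]
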